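E could not vanish past its partner: on the listed steps each E lost takes one D, so the loss of E in the west flask was capped by D.

in all of them: E 0.32 M
- west: D 0.304 M; Z 0.096 M; the very flask that is asked about, followed so far
- south: D 0.15 M; Z 0.096 M; run made earlier
- flask: D 0.304 M; Z 0.0960 M; time 8.0 h

| run | time / h | E / % | Q / % |
|---|---|---|---|
| west | 0.417 | 6 | 47 |
| west | 0.833 | 3 | 36 |
| west | 1.33 | 11 | 36 |
| west | 1.50 | 8 | 35 |
| west | 2.00 | 10 | 33 |
| west | 2.50 | 7 | 35 |
| south | 0.667 | 53 | 19 |
| south | 1.00 | 53 | 18 |
| south | 2.00 | 58 | 18 |
| south | 3.00 | 57 | 20 |
| south | 5.00 | 56 | 18 |
| south | 8.00 | 54 | 16 |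

(each reading ± 2 percentage points)

1. the state of affairs at 8.0 h: stopped, and by what, or still going (all of E has reacted / it is still moving / forward and back rates have come level / D has run out first)
2. part of the E gone at 8.0 h
3. the Q standing at 8.0 h, as a percentage of the E charged
4. the L standing at 8.0 h, as a percentage of the E charged

- reactions considered so far: E + D -> Q; D + Z -> X; Q <-> L
- the reaction counts as stopped when no species that holds the E changes by six tenths of a point or more over the second half of the time

I wrote the balance of D, the limiting reagent in the west flask, since it was charged at less than E. There that gave 95.0%: D charged over E charged, the D ceiling. If no D stayed over, each D that went to Z, one per X, came off it: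

part of E gone = D ceiling − (X formed / E charged)

The bench rule sets conversion equal to the ceiling. It stops working where Z takes a real part of D, and the west charges did not forbid that, with Z at about a third of D. So I went to the readings. The west E readings averaged 7.50% of E left, so the part gone read 2.5 percentage points under the ceiling. The south E readings averaged 55.2% of E left, so the part gone read 2 points under a south ceiling of 46.9%. I took that small gap, with a scatter of 2 points on each reading, as the toll to Z, and expected the west flask to stand just under its ceiling.

The forecast gave: D has run out first, with 92.5% of E gone, Q 35% and L 57.5% at 8.0 h, on the ground that “conversion stops just short of the D limit”.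

The west flask ended as forecast, D has run out first, with 0% of its D left at 8.00 h; 92.9% of E was gone, Q stood at 34.4% and L at 58.5%. It held 0.00682 M of X, so the balance gave 95.0% less that toll: 92.9%.

    E + D → Q (k = 43.0 L mol⁻¹ min⁻¹)
    D + Z → X (k = 1.20 L mol⁻¹ min⁻¹)
    Q ⇌ L (K = 1.70, k = 0.0410 min⁻¹)

In the neighbour flask with 0.38 M of Z, the ceiling stayed 95.0%, and its 0.0220 M of X brought the balance to 88.1%. The computed conversion there was 88.1%, with 0% of its D left.

The earlier runs and the new flask were computed for substances that don't exist; noise was put on by code.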